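## Retrosynthetic overview

1. The target is a cis-2,4-diarylchroman. Its only non-aromatic ring is the pyran ring O1–C2–C3–C4–C4a–C8a. That ring is the sum of a four-atom oxadiene O1=C8a–C4a=C4 (the ortho-quinone methide of ring A, with ring D on C4) and the alkene C3=C2 of a styrene carrying ring B.
2. First cut: the five O-benzyl groups and the ring D–C(=O) bond (aryl bromide, then aryllithium, plus the Weinreb amide of dodecanoic acid), leaving the benzyl-protected chroman core.
3. Second cut (key): C3–C4 and O1–C2 together, by an enantioselective Brønsted acid catalysed oxa-(4+2) cycloaddition of the methide with 4-vinylphenol. Both stereocentres arise here.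
4. Third cut: the methide comes from a racemic ortho-hydroxybenzhydrol, made from lithiated phloroglucinol tribenzyl ether and 4-benzyloxysalicylaldehyde.
5. Ring order: rings A, B and D are bought as arenes, and the pyran ring is the only ring formed.

Key step: step 4

Assumption: the sense of induction of the binaphthyl phosphoric acid cannot be fixed on paper for this pair of partners, so the route is written for the catalyst enantiomer that delivers the (2R,4R) series, to be identified from the first run.

## Route

Step 1
Reactants: 1 1,3,5-tris(benzyloxy)benzene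
Product: 2 2-bromo-1,3,5-tris(benzyloxy)benzene
Conditions: NBS (1.0 equiv), CH2Cl2, −78 to 0 °C, dark
Reagents that add atoms: N-bromosuccinimide, O=C1CCC(=O)N1Br
Why: Electrophilic aromatic bromination of a phloroglucinol triether is fast at low temperature, the three free positions are equivalent, and the first bromine deactivates the ring enough for one equivalent of NBS to stop at the monobromide.

Step 2
Reactants: 2 2-bromo-1,3,5-tris(benzyloxy)benzene; 3 4-(benzyloxy)-2-hydroxybenzaldehyde
Product: 6 (±)-[4-(benzyloxy)-2-hydroxyphenyl][2,4,6-tris(benzyloxy)phenyl]methanol, via 2,4,6-tris(benzyloxy)phenyllithium 4 (not isolated), via sodium 5-(benzyloxy)-2-formylphenolate 5 (not isolated)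
Conditions: 2, n-BuLi, THF, −78 °C; separately 3, NaH, THF, 0 °C; combine, −78 to 0 °C; cold aq NH4Cl; Et3N-deactivated silica
Reagents that add atoms: none
Why: Bromine–lithium exchange followed by 1,2-addition of the aryllithium to the aldehyde is the standard benzhydrol synthesis; masking the acidic phenol as its sodium salt saves the second equivalent of 4 that a free OH would destroy, and the new carbinol centre may be racemic because it is erased in step 4.

Step 3
Reactants: 7 4-acetoxystyrene
Product: 8 4-vinylphenol
Conditions: K2CO3 (10 mol %), MeOH, 0 °C to rt; used at once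
Reagents that add atoms: none
Why: Base-catalysed transesterification (methanolysis) of the aryl acetate leaves the vinyl group untouched, and freshly made 8 is free of the polymer that builds up in stored material.

Step 4
Reactants: 6 (±)-[4-(benzyloxy)-2-hydroxyphenyl][2,4,6-tris(benzyloxy)phenyl]methanol; 8 4-vinylphenol
Product: 10 cis-(2R,4R)-7-(benzyloxy)-2-(4-hydroxyphenyl)-4-[2,4,6-tris(benzyloxy)phenyl]chroman, via (E)-ortho-quinone methide 9 (not isolated)
Conditions: 3,3'-bis(2,4,6-triisopropylphenyl)-1,1'-binaphthyl-2,2'-diyl hydrogen phosphate (10 mol %, whichever enantiomer leads to the (2R,4R) series), 4 Å MS, PhMe, 0 °C to rt, slow addition of 8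
Reagents that add atoms: none
Why: The phosphoric acid protonates the benzhydrylic OH of 6 and water leaves, giving the (E)-ortho-quinone methide 9, which is held to the catalyst P–OH by a hydrogen bond at its ring A oxygen while the P=O oxygen binds the phenol OH of 8. The CH2 terminus of 8 (future C3) attacks the methide carbon C4, and the positive charge building at C2, stabilised by the para oxygen of ring B, is captured by the ring A oxygen, so the pyran ring closes as an asynchronous inverse-demand oxa-(4+2) cycloaddition (in the stepwise limit a 6-exo-trig oxa-addition onto a para-quinone methide). The closest known reaction type is the chiral Brønsted acid catalysed hetero-Diels–Alder reaction of ortho-quinone methides, generated from ortho-hydroxybenzhydrols, with styrenes and hydroxystyrenes, which delivers cis-2,4-diarylchromans. C4 is set by the face of 9 that the 3,3'-aryl pocket of the catalyst leaves open, and because both enantiomers of 6 collapse to the same planar 9 the step is enantioconvergent. C2 is set relative to C4 by the endo placement of ring B over the (E)-methide, which puts the two aryl groups cis, and any acid-induced reopening of C2–O1 should drain to the same diequatorial cis isomer without touching C4. Regioselectivity follows from polarity (C4 is the vinylogous electrophilic terminus of the oxadiene, and the CH2 of 8 is the terminus whose attack leaves the cation beside ring B); chemoselectivity over styrene oligomerisation rests on the four donor oxygens of 6, which let it ionise under an acid too weak to initiate 8.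

Step 5
Reactants: 10 cis-(2R,4R)-7-(benzyloxy)-2-(4-hydroxyphenyl)-4-[2,4,6-tris(benzyloxy)phenyl]chroman
Product: 11 (2R,4R)-7-(benzyloxy)-2-[4-(benzyloxy)phenyl]-4-[2,4,6-tris(benzyloxy)phenyl]chroman
Conditions: BnBr, K2CO3, DMF, 0 °C to rt
Reagents that add atoms: benzyl bromide, BrCc1ccccc1
Why: Williamson ether synthesis on the only free phenol removes the acidic proton ahead of the organolithium step, and O-alkylation at room temperature should outrun reversible opening of the pyran ring through a para-quinone methide, so C2 stays as set.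

Step 6
Reactants: 11 (2R,4R)-7-(benzyloxy)-2-[4-(benzyloxy)phenyl]-4-[2,4,6-tris(benzyloxy)phenyl]chroman
Product: 12 (2R,4R)-7-(benzyloxy)-2-[4-(benzyloxy)phenyl]-4-[3-bromo-2,4,6-tris(benzyloxy)phenyl]chroman
Conditions: NBS (1.0 equiv), CH2Cl2, −78 to 0 °C, dark
Reagents that add atoms: N-bromosuccinimide, O=C1CCC(=O)N1Br
Why: In this electrophilic aromatic bromination the free CH positions of ring D are activated by three oxygens (two ortho, one para) against two for ring A and one for ring B, the two ring D positions give the same constitution by rotation about the C4–aryl bond, and the neutral cold conditions leave both stereocentres alone.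

Step 7
Reactants: 13 dodecanoyl chloride
Product: 14 N-methoxy-N-methyldodecanamide
Conditions: MeNH(OMe)·HCl, K2CO3, CH2Cl2–H2O, 0 °C to rt
Reagents that add atoms: N,O-dimethylhydroxylamine hydrochloride, CNOC.Cl
Why: Schotten–Baumann acylation of the liberated hydroxylamine nitrogen by the acid chloride is faster than hydrolysis in the two-phase medium and gives the Weinreb amide directly.

Step 8
Reactants: 12 (2R,4R)-7-(benzyloxy)-2-[4-(benzyloxy)phenyl]-4-[3-bromo-2,4,6-tris(benzyloxy)phenyl]chroman; 14 N-methoxy-N-methyldodecanamide
Product: 17 1-{2,4,6-tris(benzyloxy)-3-[(2R,4R)-7-(benzyloxy)-2-(4-(benzyloxy)phenyl)chroman-4-yl]phenyl}dodecan-1-one, via ring D aryllithium 15 (not isolated), via lithium hemiaminal adduct 16 (not isolated)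
Conditions: n-BuLi, THF, −78 °C; then 14, −78 to 0 °C; aq NH4Cl
Reagents that add atoms: none
Why: Bromine–lithium exchange followed by the Weinreb ketone synthesis stops at the chelated adduct 16 until the quench, so no over-addition occurs; this basic sequence is chosen over a Lewis acid Friedel–Crafts acylation, which would strip benzyl ethers and could ionise the acid-labile C2–O1 and C4–ring D bonds.

Step 9
Reactants: 17 1-{2,4,6-tris(benzyloxy)-3-[(2R,4R)-7-(benzyloxy)-2-(4-(benzyloxy)phenyl)chroman-4-yl]phenyl}dodecan-1-one
Product: 18 1-{2,4,6-trihydroxy-3-[(2R,4R)-7-hydroxy-2-(4-hydroxyphenyl)chroman-4-yl]phenyl}dodecan-1-one (target)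
Conditions: H2 (1 atm), 10% Pd/C, EtOAc–MeOH, rt, stopped at full debenzylation
Reagents that add atoms: none
Why: Catalytic hydrogenolysis cleaves the five primary benzyl aryl ethers faster than the cyclic secondary C2–O1 bond, the ketone is hindered at first and then locked by hydrogen bonds to its two ortho hydroxyls, and the neutral medium leaves C2 and C4 unchanged.

## Compound list

1 | 1,3,5-tris(benzyloxy)benzene | c1ccc(COc2cc(OCc3ccccc3)cc(OCc3ccccc3)c2)cc1 | starting material
2 | 2-bromo-1,3,5-tris(benzyloxy)benzene | Brc1c(OCc2ccccc2)cc(OCc2ccccc2)cc1OCc1ccccc1 | intermediate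
3 | 4-(benzyloxy)-2-hydroxybenzaldehyde | O=Cc1ccc(OCc2ccccc2)cc1O | starting material
4 | 2,4,6-tris(benzyloxy)phenyllithium | [Li]c1c(OCc2ccccc2)cc(OCc2ccccc2)cc1OCc1ccccc1 | intermediate
5 | sodium 5-(benzyloxy)-2-formylphenolate | [Na+].[O-]c1cc(OCc2ccccc2)ccc1C=O | intermediate
6 | (±)-[4-(benzyloxy)-2-hydroxyphenyl][2,4,6-tris(benzyloxy)phenyl]methanol (racemic carbinol) | OC(c1ccc(OCc2ccccc2)cc1O)c1c(OCc2ccccc2)cc(OCc2ccccc2)cc1OCc1ccccc1 | intermediate
7 | 4-acetoxystyrene | CC(=O)Oc1ccc(C=C)cc1 | starting material
8 | 4-vinylphenol | C=Cc1ccc(O)cc1 | intermediate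
9 | (6E)-3-(benzyloxy)-6-{[2,4,6-tris(benzyloxy)phenyl]methylidene}cyclohexa-2,4-dien-1-one | O=C1C=C(OCc2ccccc2)C=C/C1=C\c1c(OCc2ccccc2)cc(OCc2ccccc2)cc1OCc1ccccc1 | intermediate
10 | cis-(2R,4R)-7-(benzyloxy)-2-(4-hydroxyphenyl)-4-[2,4,6-tris(benzyloxy)phenyl]chroman | c1c(OCc2ccccc2)cc(OCc2ccccc2)c([C@@H]2C[C@H](c3ccc(O)cc3)Oc3cc(OCc4ccccc4)ccc32)c1OCc1ccccc1 | intermediate
11 | (2R,4R)-7-(benzyloxy)-2-[4-(benzyloxy)phenyl]-4-[2,4,6-tris(benzyloxy)phenyl]chroman | c1c(OCc2ccccc2)cc(OCc2ccccc2)c([C@@H]2C[C@H](c3ccc(OCc4ccccc4)cc3)Oc3cc(OCc4ccccc4)ccc32)c1OCc1ccccc1 | intermediate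
12 | (2R,4R)-7-(benzyloxy)-2-[4-(benzyloxy)phenyl]-4-[3-bromo-2,4,6-tris(benzyloxy)phenyl]chroman | Brc1c(OCc2ccccc2)cc(OCc2ccccc2)c([C@@H]2C[C@H](c3ccc(OCc4ccccc4)cc3)Oc3cc(OCc4ccccc4)ccc32)c1OCc1ccccc1 | intermediate
13 | dodecanoyl chloride | CCCCCCCCCCCC(=O)Cl | starting material
14 | N-methoxy-N-methyldodecanamide | CCCCCCCCCCCC(=O)N(C)OC | intermediate
15 | ring D aryllithium derived from 12 | [Li]c1c(OCc2ccccc2)cc(OCc2ccccc2)c([C@@H]2C[C@H](c3ccc(OCc4ccccc4)cc3)Oc3cc(OCc4ccccc4)ccc32)c1OCc1ccccc1 | intermediate
16 | lithium hemiaminal adduct of 15 and 14 (new carbon undefined, transient) | [Li+].CCCCCCCCCCCC([O-])(N(C)OC)c1c(OCc2ccccc2)cc(OCc2ccccc2)c([C@@H]2C[C@H](c3ccc(OCc4ccccc4)cc3)Oc3cc(OCc4ccccc4)ccc32)c1OCc1ccccc1 | intermediate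
17 | 1-{2,4,6-tris(benzyloxy)-3-[(2R,4R)-7-(benzyloxy)-2-(4-(benzyloxy)phenyl)chroman-4-yl]phenyl}dodecan-1-one | CCCCCCCCCCCC(=O)c1c(OCc2ccccc2)cc(OCc2ccccc2)c([C@@H]2C[C@H](c3ccc(OCc4ccccc4)cc3)Oc3cc(OCc4ccccc4)ccc32)c1OCc1ccccc1 | intermediate
18 | 1-{2,4,6-trihydroxy-3-[(2R,4R)-7-hydroxy-2-(4-hydroxyphenyl)chroman-4-yl]phenyl}dodecan-1-one | CCCCCCCCCCCC(=O)c1c(O)cc(O)c([C@@H]2C[C@H](c3ccc(O)cc3)Oc3cc(O)ccc32)c1O | target

## Step count and risks

Total step count: 9. Longest linear sequence: 7 steps (1, 2, 4, 5, 6, 8, 9).

**Step 4.**
- What may go wrong: ring D is twisted out of the methide plane, and its two ortho benzyloxy groups shield both faces of C4. C–C bond formation may then become slower than acid-induced oligomerisation of 8 or self-condensation of 9. The bulky methide may also sit loosely in the catalyst pocket, which would erode facial selectivity.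
- Fallback: chirality is taken from a resolution instead of from catalysis. Setting out from 6 and 8, the same cycloaddition is run with achiral diphenyl hydrogen phosphate in warm toluene, where forcing conditions are allowed because no chiral ion pair has to be preserved. This should give the racemic cis-chroman, that is 10 together with its (2S,4S)-enantiomer F1.
- The antipodes are separated by preparative supercritical fluid chromatography on an amylose tris(3,5-dimethylphenylcarbamate) phase, and the (2R,4R) antipode re-enters the route as 10.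

**Step 8.**
- What may go wrong: the aryllithium 15 is flanked by two benzyloxy groups. It may act as a base, either by enolising 14 or by abstracting a benzylic ether proton, instead of adding to the amide. That would return debrominated material.
- Fallback: the polarity of the bond formation is reversed and no aryllithium is used. Setting out from 11, Vilsmeier–Haack formylation (POCl3, DMF, 0 °C to rt, then aq NaOAc) should strike the most electron-rich ring D and give the ring D aldehyde F2.
- Addition of undecylmagnesium bromide, C11H23MgBr, in THF at 0 °C should give the secondary carbinol F3 as a mixture of carbinol epimers. Dess–Martin oxidation (NaHCO3-buffered CH2Cl2) then removes that centre and rejoins the route at 17.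

**Step 9.**
- What may go wrong: the four benzyl ethers on ring D are hindered, so long exposure may be needed. During it, hydrogenolytic opening of the benzylic C2–O1 bond or reduction of the ketone may set in.
- Fallback: a non-reductive debenzylation. Setting out from 17, BCl3 with pentamethylbenzene as benzyl cation scavenger in CH2Cl2 at −78 °C, quenched cold with MeOH, should give 18 directly. No new compound is made (F0).

## Further compounds

F1 | step 4 | cis-(2S,4S)-7-(benzyloxy)-2-(4-hydroxyphenyl)-4-[2,4,6-tris(benzyloxy)phenyl]chroman | c1c(OCc2ccccc2)cc(OCc2ccccc2)c([C@H]2C[C@@H](c3ccc(O)cc3)Oc3cc(OCc4ccccc4)ccc32)c1OCc1ccccc1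
F2 | step 8 | 2,4,6-tris(benzyloxy)-3-[(2R,4R)-7-(benzyloxy)-2-(4-(benzyloxy)phenyl)chroman-4-yl]benzaldehyde | O=Cc1c(OCc2ccccc2)cc(OCc2ccccc2)c([C@@H]2C[C@H](c3ccc(OCc4ccccc4)cc3)Oc3cc(OCc4ccccc4)ccc32)c1OCc1ccccc1
F3 | step 8 | 1-{2,4,6-tris(benzyloxy)-3-[(2R,4R)-7-(benzyloxy)-2-(4-(benzyloxy)phenyl)chroman-4-yl]phenyl}dodecan-1-ol (both carbinol epimers) | CCCCCCCCCCCC(O)c1c(OCc2ccccc2)cc(OCc2ccccc2)c([C@@H]2C[C@H](c3ccc(OCc4ccccc4)cc3)Oc3cc(OCc4ccccc4)ccc32)c1OCc1ccccc1
F0 | step 9 | none | none
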